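**Assumption:** myrcene, 8-hydroxy-7-methoxycoumarin (daphnetin 7-methyl ether) and the L-fructose-derived ketone catalyst are taken as purchasable; the chiral ketone is a catalyst, not a starting material.

## Retrosynthetic overview

1. Target ⇒ diene ether: the C6–OH/C7–OH pair comes from the trisubstituted C6=C7 alkene by a one-flask, ketone-organocatalysed asymmetric dihydroxylation (chiral dioxirane epoxidation, then hydration in the same flask). This last step sets the only stereocentre (6S).
2. Diene ether ⇒ 8-hydroxy-7-methoxycoumarin + γ-geraniol: aryl O–CH2 bond by Mitsunobu etherification.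
3. γ-Geraniol ⇒ myrcene: anti-Markovnikov hydroboration–oxidation of the only monosubstituted alkene; the whole C10 chain is bought.
4. Rings: none is built. The coumarin bicycle is bought intact; the only ring formed is the transient oxirane of the last step, opened in the same flask.

## Route

Step 1
Reactants: 1 myrcene (7-methyl-3-methylideneocta-1,6-diene)
Product: 3 7-methyl-3-methylideneoct-6-en-1-ol (γ-geraniol), via trialkylborane 2 (not isolated)
Conditions: Sia2BH (1.0 equiv, from BH3·THF + 2 equiv 2-methylbut-2-ene), THF, 0 °C, 3 h; then 3 M NaOH, 30% H2O2, 0 °C → rt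
Reagents that add atoms: hydrogen peroxide OO (oxygen of 3); borane–tetrahydrofuran [BH3-][O+]1CCCC1 and 2-methylbut-2-ene CC=C(C)C (boron and the two 3-methylbutan-2-yl groups of 2 only)
Why: Hydroboration–oxidation, in which the bulky dialkylborane adds anti-Markovnikov to the only monosubstituted alkene terminus (the 1,1-disubstituted and trisubstituted alkenes react far more slowly) and alkaline H2O2 replaces boron by OH; no stereocentre is formed.

Step 2
Reactants: 3 7-methyl-3-methylideneoct-6-en-1-ol (1.2 equiv); 4 8-hydroxy-7-methoxy-2H-chromen-2-one
Product: 5 7-methoxy-8-[(7-methyl-3-methylideneoct-6-en-1-yl)oxy]-2H-chromen-2-one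
Conditions: PPh3 (1.3 equiv), DIAD (1.3 equiv), THF, 0 °C → rt, 12 h
Reagents that add atoms: none
Why: Mitsunobu etherification, in which the primary alcohol is activated as its alkoxyphosphonium ion and displaced (SN2 at CH2) by the acidic 8-phenoxide (pKa about 9) under neutral conditions that leave the lactone and both alkenes untouched; no stereocentre is formed.

Step 3
Reactants: 5 7-methoxy-8-[(7-methyl-3-methylideneoct-6-en-1-yl)oxy]-2H-chromen-2-one
Product: 7 8-{[(6S)-6,7-dihydroxy-7-methyl-3-methylideneoctyl]oxy}-7-methoxy-2H-chromen-2-one (target CNP0354003.1), via (S)-epoxide 6 (not isolated)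
Conditions: 1,2:4,5-di-O-isopropylidene-β-L-erythro-2,3-hexodiulo-2,6-pyranose (ent-Shi ketone, 30 mol%), 2KHSO5·KHSO4·K2SO4 (1.4 equiv KHSO5) and aq. K2CO3 co-fed over 2 h at pH 10.5, Bu4NHSO4 (5 mol%), Na2H2EDTA (trace), MeCN–DMM–H2O, 0 °C; then 1 M H2SO4 to pH 1.5, 0 °C → rt, 1 h
Reagents that add atoms: potassium peroxymonosulfate [K+].[O-]S(=O)(=O)OO (oxygen on C6); water O (hydroxyl oxygen on C7)
Why: Proposed new method: a one-flask ketone-organocatalysed asymmetric dihydroxylation run as an epoxidation–hydration relay — at pH 10.5 the dioxirane formed from the L-fructose-derived ketone and KHSO5 transfers oxygen through the spiro transition state to the face of the most electron-rich, trisubstituted C6=C7 bond that gives the (S)-oxirane 6 (the D-fructose-derived enantiomer gives R; the 1,1-disubstituted alkene and the electron-poor coumarin C3=C4 bond react much more slowly), then acidifying the same flask (Bu4NHSO4 carries the acid into the organic phase) lets water open the protonated oxirane at the tertiary carbon C7 in a borderline SN1 process, so the catalyst-made C6–O bond is never broken and 6S passes unchanged into the diol while any ring-opened coumarinate relactonises; the closest known reactions are the Shi epoxidation of trisubstituted alkenes and the separate acid hydrolysis of 2,2-dimethyl-3-alkyloxiranes, which to my knowledge have not been merged into a single site-selective catalytic dihydroxylation of a diene.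

## Compound list

1 | myrcene (7-methyl-3-methylideneocta-1,6-diene) | C=CC(=C)CCC=C(C)C | starting material
2 | bis(3-methylbutan-2-yl)(7-methyl-3-methylideneoct-6-en-1-yl)borane (mixture of diastereomers at the two 3-methylbutan-2-yl carbons) | C=C(CCB(C(C)C(C)C)C(C)C(C)C)CCC=C(C)C | intermediate
3 | 7-methyl-3-methylideneoct-6-en-1-ol (γ-geraniol) | C=C(CCO)CCC=C(C)C | intermediate
4 | 8-hydroxy-7-methoxy-2H-chromen-2-one (daphnetin 7-methyl ether) | COc1ccc2ccc(=O)oc2c1O | starting material
5 | 7-methoxy-8-[(7-methyl-3-methylideneoct-6-en-1-yl)oxy]-2H-chromen-2-one | C=C(CCOc1c(OC)ccc2ccc(=O)oc12)CCC=C(C)C | intermediate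
6 | 8-({5-[(2S)-3,3-dimethyloxiran-2-yl]-3-methylidenepentyl}oxy)-7-methoxy-2H-chromen-2-one | C=C(CCOc1c(OC)ccc2ccc(=O)oc12)CC[C@@H]1OC1(C)C | intermediate
7 | 8-{[(6S)-6,7-dihydroxy-7-methyl-3-methylideneoctyl]oxy}-7-methoxy-2H-chromen-2-one (CNP0354003.1) | C=C(CCOc1c(OC)ccc2ccc(=O)oc12)CC[C@H](O)C(C)(C)O | target

## Step count and risks

Total step count: 3. Longest linear sequence: 3 steps (1 → 3 → 5 → 7).

**Step 3 (the proposed new step; highest risk).** The two stages may not tolerate each other in one flask. The coumarin lactone can open at pH 10.5 and the resulting phenoxide can be over-oxidised by KHSO5. The 1,1-disubstituted alkene can be epoxidised competitively. The crude oxidation medium may give rearrangement instead of clean hydration. The fallback uses known chemistry only and sets the stereocentre before the ether bond is made, so the coumarin never meets base or oxidant. It sets out from 3 and comes back to the route at 6. Alcohol 3 is epoxidised under the standard buffered conditions (1,2:4,5-di-O-isopropylidene-β-L-erythro-2,3-hexodiulo-2,6-pyranose, 2KHSO5·KHSO4·K2SO4, K2CO3, pH 10.5, MeCN–DMM–H2O, 0 °C). The product, (S)-5-(3,3-dimethyloxiran-2-yl)-3-methylidenepentan-1-ol F1, is isolated and freed of any regioisomeric epoxide. F1 and phenol 4 are then coupled as in step 2 (PPh3, DIAD, THF) to give 6, now as an isolated compound. Finally 6 is hydrolysed to 7 in a separate, conventional operation (0.5 M HClO4, THF–H2O, 0 °C), which opens the oxirane at the tertiary carbon with retention at C6.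

**Step 2.** The homoallylic alkoxyphosphonium ion can undergo E2 loss (giving back 1), and the flanked 8-phenoxide may attack slowly. The fallback sets out from 3 and comes back at 5. Alcohol 3 is converted (TsCl, NaOH, THF–H2O, 0 °C) into 7-methyl-3-methylideneoct-6-en-1-yl 4-methylbenzenesulfonate F2. F2 then alkylates the cesium phenoxide of 4 (Cs2CO3, DMF, 50 °C) in a Williamson etherification to give 5.

**Step 1.** Technical myrcene is impure, and the borane may add twice or attack the 1,1-disubstituted terminus of the diene. The fallback builds the chain by C–C bond formation instead of functionalising a C10 diene. Because it replaces the first step, it sets out from no numbered compound but from two other achiral commercial compounds, 3-methylbut-3-en-1-ol F3 and 1-bromo-3-methylbut-2-ene F4, and it comes back at 3. F3 is doubly deprotonated (n-BuLi 2.2 equiv, TMEDA, Et2O–hexane, 0 °C → rt) at oxygen and at the allylic methyl group to give lithium 3-(lithiomethyl)but-3-en-1-olate F5. The carbanion of F5 is alkylated by F4 (−78 → 0 °C) at its primary carbon, and aqueous work-up gives 3.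

## Further compounds

F1 | step 3 | (S)-5-(3,3-dimethyloxiran-2-yl)-3-methylidenepentan-1-ol | C=C(CCO)CC[C@@H]1OC1(C)C
F2 | step 2 | 7-methyl-3-methylideneoct-6-en-1-yl 4-methylbenzenesulfonate | C=C(CCOS(=O)(=O)c1ccc(C)cc1)CCC=C(C)C
F3 | step 1 | 3-methylbut-3-en-1-ol (bought for this fallback) | C=C(C)CCO
F4 | step 1 | 1-bromo-3-methylbut-2-ene (bought for this fallback) | CC(C)=CCBr
F5 | step 1 | lithium 3-(lithiomethyl)but-3-en-1-olate | [Li]CC(=C)CCO[Li]
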